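**Retrosynthetic overview**

1. Feature: in the dihydrofuran ring (O1–C2–C3–C3a–C7a), C2 carries the catechol ring and is the only carbon between O1 and C3 (resorcinol ring). Both of its ring bonds, O1–C2 and C2–C3, can therefore come from one benzylic ylide carbon added to an o-quinone methide that supplies C3, C3a, C7a and O1.
2. Disconnections, backwards: acetate removal; the C4–styryl bond by a Heck reaction on a C4 bromide; exchange of methyl ethers for acetates before the stilbene exists, because the C4-styryl/C3-aryl array is expected to cyclise under strong Lewis acid; then the [4+1] annulation.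
3. o-Quinone methide precursor: a 2-[aryl(tosyl)methyl]phenol from 2-bromo-6-hydroxy-4-methoxybenzaldehyde (the aldehyde fixes the regiochemistry), 3,5-dimethoxyphenyl Grignard reagent and p-toluenesulfinic acid.
4. Ylide precursor: the benzylsulfonium salt from C2-symmetric (2S,5S)-2,5-dimethylthiolane (made from (2R,5R)-hexane-2,5-diol) and 3,4-dimethoxybenzyl bromide.
5. Ring order: the four benzene rings are bought; the dihydrofuran ring is the only ring formed (step 7), together with both stereocentres.

Key step: step 7

Assumption: the sense of induction is taken from the ylide-face model that accounts for epoxidation with this thiolane, which points to the (2S,5S)-sulfide for a 2S product (the antipode, from (2S,5S)-hexane-2,5-diol, would be used should the sense prove opposite); 3,5-dimethoxyphenylmagnesium bromide is bought as a THF solution.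

**Route**

Step 1
Reactants: 1 2-bromo-4,6-dimethoxybenzaldehyde
Product: 2 2-bromo-6-hydroxy-4-methoxybenzaldehyde
Conditions: BCl3 (1.2 equiv), CH2Cl2, −78 → 0 °C; aqueous work-up
Reagents that add atoms: none
Why: Chelation-controlled Lewis-acid O-demethylation: BCl3 binds between the aldehyde oxygen and the ortho methoxy group, so chloride removes only that methyl group and the para methoxy group stays.

Step 2
Reactants: 2 2-bromo-6-hydroxy-4-methoxybenzaldehyde; 3 3,5-dimethoxyphenylmagnesium bromide
Product: 4 3-bromo-2-[(3,5-dimethoxyphenyl)(hydroxy)methyl]-5-methoxyphenol (racemic)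
Conditions: 3 (3 equiv), THF, 0 °C → rt; sat. aq NH4Cl
Reagents that add atoms: none
Why: Grignard addition to the aldehyde, in which the first equivalent of 3 deprotonates the phenol, further reagent adds to the formyl group and bromine–magnesium exchange at the aryl bromide is slow at this temperature; the carbinol centre forms racemic and is erased in step 7.

Step 3
Reactants: 4 3-bromo-2-[(3,5-dimethoxyphenyl)(hydroxy)methyl]-5-methoxyphenol
Product: 5 3-bromo-2-[(3,5-dimethoxyphenyl)(4-methylbenzenesulfonyl)methyl]-5-methoxyphenol (racemic)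
Conditions: p-TolSO2H (2 equiv), CH2Cl2, rt
Reagents that add atoms: p-toluenesulfinic acid, Cc1ccc(cc1)S(=O)O
Why: Acid-promoted SN1 substitution of the benzhydrol, in which the sulfinic acid ionises the alcohol to a cation stabilised by the ortho-hydroxy and para-methoxy groups and the sulfur of the sulfinate captures it, the usual entry to 2-(1-tosylalkyl)phenols.

Step 4
Reactants: 6 (2R,5R)-hexane-2,5-diol
Product: 7 (2R,5R)-hexane-2,5-diyl dimethanesulfonate
Conditions: MsCl (2.5 equiv), Et3N, CH2Cl2, −20 → 0 °C
Reagents that add atoms: methanesulfonyl chloride, CS(=O)(=O)Cl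
Why: O-Sulfonylation of both secondary alcohols forms only O–S bonds, so the two stereocentres are untouched.

Step 5
Reactants: 7 (2R,5R)-hexane-2,5-diyl dimethanesulfonate
Product: 8 (2S,5S)-2,5-dimethylthiolane
Conditions: Na2S·9H2O, DMSO, rt; pentane extraction, distillation
Reagents that add atoms: sodium sulfide, [Na+].[Na+].[S-2]
Why: Double SN2 displacement by sulfide, first intermolecular and then 5-exo-tet, inverts each carbon once, so the (2R,5R)-dimesylate should give the C2-symmetric (2S,5S)-thiolane.

Step 6
Reactants: 8 (2S,5S)-2,5-dimethylthiolane; 9 3,4-dimethoxybenzyl bromide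
Product: 10 (2S,5S)-1-(3,4-dimethoxybenzyl)-2,5-dimethylthiolan-1-ium tetrafluoroborate
Conditions: AgBF4, CH2Cl2, 0 °C → rt, dark (sulfide and bromide premixed); filter, precipitate with Et2O
Reagents that add atoms: silver tetrafluoroborate, [Ag+].F[B-](F)(F)F
Why: S-Alkylation of the sulfide by the activated benzylic bromide is driven to completion by precipitation of silver bromide, and because the two sulfur lone pairs are equivalent by symmetry a single sulfonium salt forms.

Step 7
Reactants: 5 3-bromo-2-[(3,5-dimethoxyphenyl)(4-methylbenzenesulfonyl)methyl]-5-methoxyphenol; 10 (2S,5S)-1-(3,4-dimethoxybenzyl)-2,5-dimethylthiolan-1-ium tetrafluoroborate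
Product: 14 (2S,3S)-4-bromo-2-(3,4-dimethoxyphenyl)-3-(3,5-dimethoxyphenyl)-6-methoxy-2,3-dihydro-1-benzofuran, via o-quinone methide 11 (not isolated), via sulfonium ylide 12 (not isolated), via phenoxide sulfonium zwitterion 13 (not isolated)
Conditions: 10 (1.5 equiv), Cs2CO3 (3 equiv), MeCN, −20 → 0 °C, Ar; sulfide 8 recovered
Reagents that add atoms: none
Why: Carbonate deprotonates the phenol of 5, which loses sulfinate by 1,4-elimination to give o-quinone methide 11, and in equilibrium deprotonates 10 to the benzylic ylide 12; the ylide carbon adds to the methide carbon (conjugate addition, C2–C3), irreversibly because the benzene ring is regained, to give zwitterion 13, whose phenoxide oxygen displaces the thiolane at the benzylic carbon by intramolecular SN2 with inversion (O1–C2). The closest known reaction type is the base-mediated [4+1] annulation of o-quinone methides, released in situ from 2-(1-tosylalkyl)phenols, with sulfonium ylides to give trans-2,3-dihydrobenzofurans; the dihydrofuran ring closes in the 5-exo-tet mode. C2 is controlled by the C2-symmetric thiolane: the ylide keeps its aryl group turned away from the ring, the methyl group cis to the ylide carbon covers one face, and attack through the open face (the bias that sets the sense of epoxidation with this sulfide) should give the R sulfonium carbon of 13 and, after inversion in the closure, 2S. C3 is set relative to C2 in the same addition through a staggered transition state with the sulfonium group anti to the quinoid ring and the two aryl groups anti to each other, which is already the conformer needed for backside closure and leads to the trans (2S,3S) ring, also the more stable isomer. The step needs C-alkylation of the ylide by the methide carbon to outrun O-benzylation of the phenoxide of 5 by 10 and self-condensation of 11: the hindered phenoxide ejects sulfinate quickly, the 3,5-dimethoxyphenyl group stabilises 11, both reactive partners are present only in low concentration, and the C4 bromine is a spectator. Any cis isomer is removed by chromatography and not equilibrated, because epimerisation at C2 would lead into the enantiomeric trans series.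

Step 8
Reactants: 14 (2S,3S)-4-bromo-2-(3,4-dimethoxyphenyl)-3-(3,5-dimethoxyphenyl)-6-methoxy-2,3-dihydro-1-benzofuran
Product: 15 4-[(2S,3S)-4-bromo-3-(3,5-dihydroxyphenyl)-6-hydroxy-2,3-dihydro-1-benzofuran-2-yl]benzene-1,2-diol
Conditions: BBr3 (12 equiv), CH2Cl2, −78 → 0 °C; MeOH, then water
Reagents that add atoms: none
Why: Lewis-acid ether cleavage removes all five methyl groups before the stilbene is attached, since the C4-styryl/C3-resorcinol array would be prone to acid-induced seven-membered ring closure, and a reversible opening of the C2–O1 benzylic ether should only return the more stable trans ring because C3 is untouched.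

Step 9
Reactants: 15 4-[(2S,3S)-4-bromo-3-(3,5-dihydroxyphenyl)-6-hydroxy-2,3-dihydro-1-benzofuran-2-yl]benzene-1,2-diol
Product: 16 (2S,3S)-4-bromo-2-(3,4-diacetoxyphenyl)-3-(3,5-diacetoxyphenyl)-2,3-dihydro-1-benzofuran-6-yl acetate (pentaacetate)
Conditions: Ac2O, pyridine, DMAP (cat.), CH2Cl2, 0 °C → rt
Reagents that add atoms: acetic anhydride, CC(=O)OC(C)=O
Why: Exhaustive O-acetylation (DMAP-catalysed acyl transfer) masks the five phenols as base-labile esters that tolerate the palladium step.

Step 10
Reactants: 16 pentaacetate bromide; 17 4-acetoxystyrene (4-ethenylphenyl acetate)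
Product: 18 scirpusin A hexaacetate, (2S,3S)-configured, (E)-alkene
Conditions: Pd2(dba)3 (cat.), [HP(t-Bu)3]BF4 (cat.), Cy2NMe, 1,4-dioxane, 90 °C
Reagents that add atoms: none
Why: Mizoroki–Heck reaction, in which oxidative addition at C4–Br, syn insertion of the styrene with the aryl group going to the terminal carbon and syn β-hydride elimination give the (E)-stilbene; the bulky electron-rich phosphine is chosen for the bromide flanked by the C3 aryl group, and the stereocentres are not involved.

Step 11
Reactants: 18 scirpusin A hexaacetate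
Product: 19 scirpusin A
Conditions: K2CO3 (cat.), degassed MeOH, 0 °C → rt, Ar; then Amberlite IR-120 (H+)
Reagents that add atoms: none
Why: Base-catalysed transesterification (Zemplén-type methanolysis) cleaves the six aryl acetates under mild, non-acidic conditions that leave the stilbene, the dihydrofuran ring and both stereocentres alone, with air excluded because the catecholate is easily oxidised.

**Compound list**

1 | 2-bromo-4,6-dimethoxybenzaldehyde | COc1cc(Br)c(C=O)c(OC)c1 | starting material
2 | 2-bromo-6-hydroxy-4-methoxybenzaldehyde | COc1cc(O)c(C=O)c(Br)c1 | intermediate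
3 | 3,5-dimethoxyphenylmagnesium bromide (THF solution) | COc1cc(OC)cc([Mg]Br)c1 | starting material
4 | 3-bromo-2-[(3,5-dimethoxyphenyl)(hydroxy)methyl]-5-methoxyphenol (racemic) | COc1cc(OC)cc(C(O)c2c(O)cc(OC)cc2Br)c1 | intermediate
5 | 3-bromo-2-[(3,5-dimethoxyphenyl)(4-methylbenzenesulfonyl)methyl]-5-methoxyphenol (racemic) | COc1cc(OC)cc(C(c2c(O)cc(OC)cc2Br)S(=O)(=O)c2ccc(C)cc2)c1 | intermediate
6 | (2R,5R)-hexane-2,5-diol | C[C@@H](O)CC[C@@H](C)O | starting material
7 | (2R,5R)-hexane-2,5-diyl dimethanesulfonate | C[C@@H](OS(C)(=O)=O)CC[C@@H](C)OS(C)(=O)=O | intermediate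
8 | (2S,5S)-2,5-dimethylthiolane | C[C@H]1CC[C@H](C)S1 | intermediate
9 | 3,4-dimethoxybenzyl bromide | COc1ccc(CBr)cc1OC | starting material
10 | (2S,5S)-1-(3,4-dimethoxybenzyl)-2,5-dimethylthiolan-1-ium tetrafluoroborate | C[C@H]1CC[C@H](C)[S+]1Cc1ccc(OC)c(OC)c1.F[B-](F)(F)F | intermediate
11 | 3-bromo-2-(3,5-dimethoxybenzylidene)-5-methoxycyclohexa-3,5-dien-1-one (o-quinone methide; exocyclic alkene geometry left open) | COC1=CC(=O)C(=Cc2cc(OC)cc(OC)c2)C(Br)=C1 | intermediate (not isolated)
12 | (2S,5S)-1-(3,4-dimethoxybenzylidene)-2,5-dimethylthiolane ylide | C[C@H]1CC[C@H](C)[S+]1[CH-]c1ccc(OC)c(OC)c1 | intermediate (not isolated)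
13 | 3-bromo-2-[(1S,2R)-2-(3,4-dimethoxyphenyl)-1-(3,5-dimethoxyphenyl)-2-[(2S,5S)-2,5-dimethylthiolan-1-ium-1-yl]ethyl]-5-methoxyphenolate (zwitterion; sulfonium carbon R, diarylmethine carbon S) | COc1cc([O-])c([C@H](c2cc(OC)cc(OC)c2)[C@H](c2ccc(OC)c(OC)c2)[S+]2[C@@H](C)CC[C@@H]2C)c(Br)c1 | intermediate (not isolated)
14 | (2S,3S)-4-bromo-2-(3,4-dimethoxyphenyl)-3-(3,5-dimethoxyphenyl)-6-methoxy-2,3-dihydro-1-benzofuran | Brc1cc(OC)cc2c1[C@H](c1cc(OC)cc(OC)c1)[C@@H](c1ccc(OC)c(OC)c1)O2 | intermediate
15 | 4-[(2S,3S)-4-bromo-3-(3,5-dihydroxyphenyl)-6-hydroxy-2,3-dihydro-1-benzofuran-2-yl]benzene-1,2-diol | Brc1cc(O)cc2c1[C@H](c1cc(O)cc(O)c1)[C@@H](c1ccc(O)c(O)c1)O2 | intermediate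
16 | (2S,3S)-4-bromo-2-(3,4-diacetoxyphenyl)-3-(3,5-diacetoxyphenyl)-2,3-dihydro-1-benzofuran-6-yl acetate | Brc1cc(OC(C)=O)cc2c1[C@H](c1cc(OC(C)=O)cc(OC(C)=O)c1)[C@@H](c1ccc(OC(C)=O)c(OC(C)=O)c1)O2 | intermediate
17 | 4-acetoxystyrene (4-ethenylphenyl acetate) | C=Cc1ccc(OC(C)=O)cc1 | starting material
18 | scirpusin A hexaacetate, (2S,3S), (E) | CC(=O)Oc1ccc(/C=C/c2cc(OC(C)=O)cc3c2[C@H](c2cc(OC(C)=O)cc(OC(C)=O)c2)[C@@H](c2ccc(OC(C)=O)c(OC(C)=O)c2)O3)cc1 | intermediate
19 | scirpusin A, 4-[(2S,3S)-3-(3,5-dihydroxyphenyl)-6-hydroxy-4-[(E)-2-(4-hydroxyphenyl)ethenyl]-2,3-dihydro-1-benzofuran-2-yl]benzene-1,2-diol | Oc1ccc(/C=C/c2cc(O)cc3c2[C@H](c2cc(O)cc(O)c2)[C@@H](c2ccc(O)c(O)c2)O3)cc1 | target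

**Step count**

Total: 11 steps. Longest linear sequence: 8 steps (1 → 2 → 4 → 5 → 14 → 15 → 16 → 18 → 19; the branch 6 → 7 → 8 → 10 → 14 → 19 is equally long).

**Steps most likely to fail**

Step 7. What may go wrong: the two faces of ylide 12 are not discriminated well enough (low enantiomeric purity), the addition takes the wrong relative topicity (cis isomer), or 10 is consumed by O-benzylation of the phenoxide. Fallback, resolution in place of reagent control: tetrahydrothiophene is alkylated with 9 and AgBF4 to the achiral salt 1-(3,4-dimethoxybenzyl)thiolan-1-ium tetrafluoroborate F1. The same carbonate-mediated annulation of 5 with this salt should give racemic trans-4-bromo-2-(3,4-dimethoxyphenyl)-3-(3,5-dimethoxyphenyl)-6-methoxy-2,3-dihydro-1-benzofuran F2. This is resolved by preparative chromatography on a polysaccharide-carbamate chiral stationary phase; the (2S,3S) enantiomer is 14, and the route continues with step 8.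

Step 8. What may go wrong: the Lewis acid opens the C2–O1 benzylic ether irreversibly (Friedel–Crafts or elimination chemistry of the C2 cation) in competition with the five demethylations, or the catechol ethers are cleaved incompletely. Fallback, nucleophilic ether cleavage at the end with no Lewis acid and no acetates: starting from 14, a Heck coupling with 4-methoxystyrene under the conditions of step 10 should give scirpusin A hexamethyl ether F3. Heating this with excess sodium trimethylsilanethiolate in 1,3-dimethyl-2-imidazolidinone (about 185 °C) removes each methyl group by SN2 attack of sulfur at the methyl carbon. Each phenoxide is silylated as it forms, which keeps the rings neutral so that the vicinal and the meta methoxy groups are all cleaved. The resulting hexakis(trimethylsilyl) ether of scirpusin A F4 is hydrolysed on work-up with aqueous methanol and gives the target 19 directly. No cation can form at C2 or at the stilbene under these conditions. The aryl bromide is coupled first because thiolates can substitute aryl bromides at this temperature.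

Step 10. What may go wrong: oxidative addition and migratory insertion at the C4–Br bond, which is flanked by the C3 aryl group, are slow, so that polymerisation of the styrene or arylation at its internal carbon takes over. Fallback, roles of the partners exchanged: Stille coupling of 16 with tributyl(vinyl)stannane (Pd(PPh3)4, toluene, 100 °C; neutral, so the acetates survive) should give (2S,3S)-2-(3,4-diacetoxyphenyl)-3-(3,5-diacetoxyphenyl)-4-ethenyl-2,3-dihydro-1-benzofuran-6-yl acetate F5. A Heck reaction of this terminal alkene with 4-iodophenyl acetate (Pd(OAc)2, Et3N, DMF, 80 °C), in which oxidative addition now takes place at an unhindered aryl iodide, should give hexaacetate 18, and the route resumes at step 11.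

**Further compounds**

F1 | step 7 | 1-(3,4-dimethoxybenzyl)thiolan-1-ium tetrafluoroborate | COc1ccc(C[S+]2CCCC2)cc1OC.F[B-](F)(F)F
F2 | step 7 | racemic trans-4-bromo-2-(3,4-dimethoxyphenyl)-3-(3,5-dimethoxyphenyl)-6-methoxy-2,3-dihydro-1-benzofuran (1:1 mixture of 14 and its (2R,3R) enantiomer) | Brc1cc(OC)cc2c1[C@H](c1cc(OC)cc(OC)c1)[C@@H](c1ccc(OC)c(OC)c1)O2.Brc1cc(OC)cc2c1[C@@H](c1cc(OC)cc(OC)c1)[C@H](c1ccc(OC)c(OC)c1)O2
F3 | step 8 | scirpusin A hexamethyl ether, (2S,3S), (E) | COc1ccc(/C=C/c2cc(OC)cc3c2[C@H](c2cc(OC)cc(OC)c2)[C@@H](c2ccc(OC)c(OC)c2)O3)cc1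
F4 | step 8 | hexakis(trimethylsilyl) ether of scirpusin A, (2S,3S), (E) | C[Si](C)(C)Oc1ccc(/C=C/c2cc(O[Si](C)(C)C)cc3c2[C@H](c2cc(O[Si](C)(C)C)cc(O[Si](C)(C)C)c2)[C@@H](c2ccc(O[Si](C)(C)C)c(O[Si](C)(C)C)c2)O3)cc1
F5 | step 10 | (2S,3S)-2-(3,4-diacetoxyphenyl)-3-(3,5-diacetoxyphenyl)-4-ethenyl-2,3-dihydro-1-benzofuran-6-yl acetate | C=Cc1cc(OC(C)=O)cc2c1[C@H](c1cc(OC(C)=O)cc(OC(C)=O)c1)[C@@H](c1ccc(OC(C)=O)c(OC(C)=O)c1)O2
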